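**Plan**

- Retrosynthesis (clerodane numbering: ring A = C1–C5 and C10, ring B = C5–C10, side chain C11–C16): cut the icosanoate C–O bond, then C12–C13 (B-alkyl Suzuki–Miyaura), then the C4–CH3 bond (enol triflate), then C5–C10 and C2–C3 together, which opens the whole decalin to an acyclic keto enal.
- Enabling feature: in ring A the methyl-bearing alkene carbon C4 sits between the quaternary ring-fusion carbon C5 and C3. Written as a C4 ketone, C5 and C3 are the two α-carbons of one carbonyl (a 1,3-bis-nucleophile). The other half of ring A, C10–C1–C2, is then the β-carbon, α-carbon and carbonyl carbon of an enal on the quaternary C9 (a 1,3-bis-electrophile without γ-hydrogens).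
- Forward order: chiral lactone → C8/C9 stereodiad → open-chain keto enal → in one flask, Michael addition closes ring B (C5–C10) and aldol condensation closes ring A (C2–C3) → enone → C3=C4 methyl alkene → side chain by hydroboration/Suzuki coupling → ester.
- Stereochemistry: C8 comes from (S)-β-methyl-γ-butyrolactone; C9 from an anti-selective aldol on the lactone enolate; C10 and C5 from a chair transition state of the cascade anchored by C8/C9; the C13=C14 geometry from trans-hydroalumination/iodination, retained in the coupling.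

Key step: step 9

Assumption: (S)-4-methyldihydrofuran-2(3H)-one (1) is taken as a catalogue compound; otherwise it is one step from 4-methylfuran-2(5H)-one by CuH-catalysed asymmetric conjugate reduction.

**Route**

Step 1
Reactants: 1 (S)-4-methyldihydrofuran-2(3H)-one
Product: 2 (3S,4S)-3,4-dimethyldihydrofuran-2(3H)-one
Conditions: LiN(i-Pr)2, THF, −78 °C; MeI, −78 → −40 °C
Reagents that add atoms: iodomethane (CI)
Why: Alkylation of the lithium enolate of a β-substituted γ-butyrolactone should occur anti to the C4 methyl group to give the trans isomer, although this centre is planarised again in step 2.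

Step 2
Reactants: 2 (3S,4S)-3,4-dimethyldihydrofuran-2(3H)-one
Product: 3 (3R,4S)-3-(1-hydroxyethyl)-3,4-dimethyldihydrofuran-2(3H)-one (carbinol epimers)
Conditions: LiN(i-Pr)2, THF, −78 °C; CH3CHO (3 equiv), −78 °C; AcOH quench at −78 °C
Reagents that add atoms: acetaldehyde (CC=O)
Why: Aldol addition of the tetrasubstituted lactone enolate, in which acetaldehyde should approach the face anti to the adjacent C4 methyl group, creates the quaternary centre (future C9) with its methyl cis and the two-carbon branch trans to the ring methyl.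

Step 3
Reactants: 3 (3R,4S)-3-(1-hydroxyethyl)-3,4-dimethyldihydrofuran-2(3H)-one
Product: 4 (3S,4S)-3-ethenyl-3,4-dimethyldihydrofuran-2(3H)-one
Conditions: Burgess reagent, PhMe, 80 °C
Reagents that add atoms: none
Why: Burgess dehydration is a thermal syn-elimination of the derived sulfamate, and because the carbinol is flanked by a quaternary carbon the only β-hydrogens are those of the methyl group, so the terminal vinyl group is the sole alkene possible.

Step 4
Reactants: 4 (3S,4S)-3-ethenyl-3,4-dimethyldihydrofuran-2(3H)-one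
Product: 5 (3S,4S)-3-ethenyl-3,4-dimethyltetrahydrofuran-2-ol (lactol; anomer mixture)
Conditions: i-Bu2AlH (1.1 equiv), CH2Cl2, −78 °C
Reagents that add atoms: none
Why: Partial reduction of a lactone to the lactol by i-Bu2AlH at low temperature, helped by the α-quaternary centre, which stabilises the tetrahedral aluminate against over-reduction.

Step 5
Reactants: 5 (3S,4S)-3-ethenyl-3,4-dimethyltetrahydrofuran-2-ol
Product: 6 (2S,3R)-3-[2-(1,3-dioxolan-2-yl)ethenyl]-2,3-dimethylpent-4-en-1-ol (E/Z mixture at the acetal-bearing alkene)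
Conditions: [(1,3-dioxolan-2-yl)methyl]PPh3Br (3 equiv), KOt-Bu (3 equiv), THF, 0 → 45 °C
Reagents that add atoms: (1,3-dioxolan-2-ylmethyl)triphenylphosphonium bromide ([Br-].C(C1OCCO1)[P+](c1ccccc1)(c1ccccc1)c1ccccc1)
Why: Wittig olefination of the ring-opened hydroxy aldehyde form of the lactol with a non-stabilised acetal ylide installs the masked enal without offering the freed primary alcohol a Michael acceptor to add to.

Step 6
Reactants: 6 (2S,3R)-3-[2-(1,3-dioxolan-2-yl)ethenyl]-2,3-dimethylpent-4-en-1-ol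
Product: 7 2-[(3R,4S)-3-ethenyl-5-iodo-3,4-dimethylpent-1-en-1-yl]-1,3-dioxolane (E/Z mixture)
Conditions: I2, PPh3, imidazole, CH2Cl2, 0 → 23 °C
Reagents that add atoms: iodine (II)
Why: Appel-type iodination of the primary alcohol under imidazole buffering, which leaves the dioxolane and both alkenes untouched.

Step 7
Reactants: 7 2-[(3R,4S)-3-ethenyl-5-iodo-3,4-dimethylpent-1-en-1-yl]-1,3-dioxolane; 8 3-methylbut-3-en-2-one (5 equiv)
Product: 9 (6R,7S)-7-[2-(1,3-dioxolan-2-yl)ethenyl]-3,6,7-trimethylnon-8-en-2-one (C3 epimers; E/Z mixture)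
Conditions: Bu3SnH (1.3 equiv, slow addition), AIBN (0.1 equiv), PhH, 80 °C
Reagents that add atoms: none
Why: Giese addition of the primary alkyl radical to the unhindered terminus of the 1,1-disubstituted enone, followed by hydrogen transfer from Bu3SnH, delivers the α-methyl methyl ketone, whose new α-centre is uncontrolled and irrelevant because it is enolised in step 9.

Step 8
Reactants: 9 (6R,7S)-7-[2-(1,3-dioxolan-2-yl)ethenyl]-3,6,7-trimethylnon-8-en-2-one
Product: 10 (2E,4S,5R)-4-ethenyl-4,5,8-trimethyl-9-oxodec-2-enal (C8 epimers)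
Conditions: aq. HCl (1 M, cat.), THF, 23 °C
Reagents that add atoms: water (O)
Why: Acid-catalysed acetal hydrolysis unmasks the enal, and the conjugated aldehyde should equilibrate to the E isomer under the same conditions.

Step 9
Reactants: 10 (2E,4S,5R)-4-ethenyl-4,5,8-trimethyl-9-oxodec-2-enal
Product: 13 (4aR,5S,6R,8aR)-5-ethenyl-5,6,8a-trimethyl-4a,5,6,7,8,8a-hexahydronaphthalen-1(4H)-one, via cyclohexyl keto aldehyde 11 (not isolated), via β-hydroxy ketone 12 (not isolated)
Conditions: KOt-Bu (0.3 equiv), t-BuOH–THF (1:4), 0.005 M, 0 → 23 °C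
Reagents that add atoms: none
Why: Reversible enolisation by KOt-Bu gives both ketone enolates, but only the tetrasubstituted C5 enolate can reach the enal β-carbon C10 through a six-membered transition state, so a Michael addition forms C5–C10 and closes ring B (6-enolexo-exo-trig); the methyl-side enolate (C3) of the resulting 1,5-keto aldehyde then adds to the aldehyde carbon C2 (6-enolendo-exo-trig aldol, ring A) and E1cB loss of water gives the enone. The closest known reaction type is the base-mediated Michael–aldol condensation of Robinson-type annulations, here as the intramolecular form of the [3+3] union of an α-branched methyl ketone with an acrylic acceptor. C10 should be set in a chair transition state of the forming ring B in which the C8 methyl is equatorial, the C9 methyl axial and the enal arm pseudo-equatorial, which puts H10 axial and anti to the C9 methyl. C5 should be set in the same transition state because the solvated potassium enolate arm (C4), locked in the plane perpendicular to the forming bond, is larger than the C5 methyl and takes the pseudo-equatorial site anti to C9, leaving the methyl axial, which after ring A closure means the trans ring fusion; the carbinol centre at C2 is erased by dehydration. The step needs chemoselectivity (Michael addition before any aldol chemistry at the enal) and facial selectivity at C5: the first is secured by the quaternary C9, which leaves the enal without γ-hydrogens and makes every alternative ring closure four- or eight-membered, and by high dilution against bimolecular aldol reactions; the second rests on the size difference just described.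

Step 10
Reactants: 13 (4aR,5S,6R,8aR)-5-ethenyl-5,6,8a-trimethyl-4a,5,6,7,8,8a-hexahydronaphthalen-1(4H)-one
Product: 15 (4aR,5S,6R,8aR)-5-ethenyl-5,6,8a-trimethyl-3,4,4a,5,6,7,8,8a-octahydronaphthalen-1-yl trifluoromethanesulfonate, via lithium enolate 14 (not isolated)
Conditions: LiBH(s-Bu)3 (1.05 equiv), THF, −78 °C; PhNTf2, −78 → 23 °C
Reagents that add atoms: N-phenylbis(trifluoromethanesulfonimide) (O=S(=O)(N(c1ccccc1)S(=O)(=O)C(F)(F)F)C(F)(F)F)
Why: Conjugate reduction of a β-unsubstituted cyclohexenone whose carbonyl is screened by the quaternary C5 gives the C3=C4 lithium enolate regiospecifically, and O-sulfonylation with PhNTf2 fixes that double bond position as the enol triflate.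

Step 11
Reactants: 15 (4aR,5S,6R,8aR)-5-ethenyl-5,6,8a-trimethyl-3,4,4a,5,6,7,8,8a-octahydronaphthalen-1-yl trifluoromethanesulfonate
Product: 16 (1S,2R,4aR,8aR)-1-ethenyl-1,2,4a,5-tetramethyl-1,2,3,4,4a,7,8,8a-octahydronaphthalene
Conditions: MeMgBr, Fe(acac)3 (5 mol%), THF–NMP, −20 → 0 °C
Reagents that add atoms: methylmagnesium bromide (C[Mg]Br)
Why: Iron-catalysed Kumada-type cross-coupling of the alkenyl triflate with MeMgBr replaces the triflate by methyl without moving the double bond or touching the isolated vinyl group.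

Step 12
Reactants: 17 but-2-yne-1,4-diol
Product: 18 4-{[tert-butyl(dimethyl)silyl]oxy}but-2-yn-1-ol
Conditions: NaH (1.0 equiv), THF, 23 °C; TBSCl (1.0 equiv)
Reagents that add atoms: tert-butyldimethylsilyl chloride (CC(C)(C)[Si](C)(C)Cl)
Why: Monosilylation of a symmetrical diol through its sparingly soluble monosodium alkoxide.

Step 13
Reactants: 18 4-{[tert-butyl(dimethyl)silyl]oxy}but-2-yn-1-ol
Product: 20 (Z)-4-{[tert-butyl(dimethyl)silyl]oxy}-3-iodobut-2-en-1-ol, via cyclic alkenylalanate 19 (not isolated)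
Conditions: NaAlH2(OCH2CH2OMe)2, THF, 0 → 23 °C; I2, −78 °C
Reagents that add atoms: iodine (II)
Why: Hydroxyl-directed trans-hydroalumination of the propargylic alcohol places aluminium on the distal alkyne carbon in a five-membered alkoxyalanate, and iodinolysis with retention gives the Z iodoalkene.

Step 14
Reactants: 16 (1S,2R,4aR,8aR)-1-ethenyl-1,2,4a,5-tetramethyl-1,2,3,4,4a,7,8,8a-octahydronaphthalene; 20 (Z)-4-{[tert-butyl(dimethyl)silyl]oxy}-3-iodobut-2-en-1-ol
Product: 22 (2E)-3-({[tert-butyl(dimethyl)silyl]oxy}methyl)-5-[(1S,2R,4aR,8aR)-1,2,4a,5-tetramethyl-1,2,3,4,4a,7,8,8a-octahydronaphthalen-1-yl]pent-2-en-1-ol, via B-alkyl-9-BBN 21 (not isolated)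
Conditions: 9-BBN, THF, 0 → 40 °C; then 20, Pd(dppf)Cl2 (5 mol%), AsPh3, Cs2CO3, DMF–H2O, 23 °C
Reagents that add atoms: none
Why: 9-BBN hydroborates only the monosubstituted vinyl group at its terminus, and the B-alkyl Suzuki–Miyaura coupling then proceeds with retention of the iodoalkene geometry, so C12 ends cis to the CH2OH carbon as in the target.

Step 15
Reactants: 22 (2E)-3-({[tert-butyl(dimethyl)silyl]oxy}methyl)-5-[(1S,2R,4aR,8aR)-1,2,4a,5-tetramethyl-1,2,3,4,4a,7,8,8a-octahydronaphthalen-1-yl]pent-2-en-1-ol; 23 icosanoyl chloride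
Product: 24 (2E)-3-({[tert-butyl(dimethyl)silyl]oxy}methyl)-5-[(1S,2R,4aR,8aR)-1,2,4a,5-tetramethyl-1,2,3,4,4a,7,8,8a-octahydronaphthalen-1-yl]pent-2-en-1-yl icosanoate
Conditions: Et3N, DMAP (cat.), CH2Cl2, 0 → 23 °C
Reagents that add atoms: none
Why: DMAP-catalysed acylation of the only free hydroxyl group, which is primary and allylic.

Step 16
Reactants: 24 (2E)-3-({[tert-butyl(dimethyl)silyl]oxy}methyl)-5-[(1S,2R,4aR,8aR)-1,2,4a,5-tetramethyl-1,2,3,4,4a,7,8,8a-octahydronaphthalen-1-yl]pent-2-en-1-yl icosanoate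
Product: 25 (2E)-3-(hydroxymethyl)-5-[(1S,2R,4aR,8aR)-1,2,4a,5-tetramethyl-1,2,3,4,4a,7,8,8a-octahydronaphthalen-1-yl]pent-2-en-1-yl icosanoate (target)
Conditions: HF·pyridine, pyridine–THF, 0 → 23 °C
Reagents that add atoms: none
Why: Fluoride-mediated cleavage of the primary silyl ether under buffered conditions that spare the allylic ester, while the trans disposition of the two oxygenated carbons across the alkene rules out acyl migration.

**Compound list**

1 | (S)-4-methyldihydrofuran-2(3H)-one | C[C@@H]1COC(=O)C1 | starting material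
2 | (3S,4S)-3,4-dimethyldihydrofuran-2(3H)-one | C[C@@H]1COC(=O)[C@H]1C | intermediate
3 | (3R,4S)-3-(1-hydroxyethyl)-3,4-dimethyldihydrofuran-2(3H)-one (carbinol epimers) | C[C@@H]1COC(=O)[C@@]1(C)C(C)O | intermediate
4 | (3S,4S)-3-ethenyl-3,4-dimethyldihydrofuran-2(3H)-one | C[C@@H]1COC(=O)[C@@]1(C)C=C | intermediate
5 | (3S,4S)-3-ethenyl-3,4-dimethyltetrahydrofuran-2-ol (anomer mixture) | C[C@@H]1COC(O)[C@@]1(C)C=C | intermediate
6 | (2S,3R)-3-[2-(1,3-dioxolan-2-yl)ethenyl]-2,3-dimethylpent-4-en-1-ol (E/Z mixture) | OC[C@@H](C)[C@](C)(C=C)C=CC1OCCO1 | intermediate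
7 | 2-[(3R,4S)-3-ethenyl-5-iodo-3,4-dimethylpent-1-en-1-yl]-1,3-dioxolane (E/Z mixture) | IC[C@@H](C)[C@](C)(C=C)C=CC1OCCO1 | intermediate
8 | 3-methylbut-3-en-2-one | CC(=O)C(C)=C | starting material
9 | (6R,7S)-7-[2-(1,3-dioxolan-2-yl)ethenyl]-3,6,7-trimethylnon-8-en-2-one (C3 epimers; E/Z mixture) | CC(=O)C(C)CC[C@@H](C)[C@](C)(C=C)C=CC1OCCO1 | intermediate
10 | (2E,4S,5R)-4-ethenyl-4,5,8-trimethyl-9-oxodec-2-enal (C8 epimers) | CC(=O)C(C)CC[C@@H](C)[C@](C)(C=C)/C=C/C=O | intermediate
11 | 2-[(1R,2S,3R,6R)-6-acetyl-2-ethenyl-2,3,6-trimethylcyclohexyl]acetaldehyde | C=C[C@@]1(C)[C@H](C)CC[C@@](C)(C(C)=O)[C@@H]1CC=O | intermediate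
12 | (4aR,5S,6R,8aR)-5-ethenyl-3-hydroxy-5,6,8a-trimethyl-3,4,4a,5,6,7,8,8a-octahydronaphthalen-1(2H)-one (carbinol epimers) | C=C[C@@]1(C)[C@H](C)CC[C@@]2(C)C(=O)CC(O)C[C@H]12 | intermediate
13 | (4aR,5S,6R,8aR)-5-ethenyl-5,6,8a-trimethyl-4a,5,6,7,8,8a-hexahydronaphthalen-1(4H)-one | C=C[C@@]1(C)[C@H](C)CC[C@@]2(C)C(=O)C=CC[C@H]12 | intermediate
14 | lithium (4aR,5S,6R,8aR)-5-ethenyl-5,6,8a-trimethyl-3,4,4a,5,6,7,8,8a-octahydronaphthalen-1-olate | C=C[C@@]1(C)[C@H](C)CC[C@@]2(C)C([O-])=CCC[C@H]12.[Li+] | intermediate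
15 | (4aR,5S,6R,8aR)-5-ethenyl-5,6,8a-trimethyl-3,4,4a,5,6,7,8,8a-octahydronaphthalen-1-yl trifluoromethanesulfonate | C=C[C@@]1(C)[C@H](C)CC[C@@]2(C)C(OS(=O)(=O)C(F)(F)F)=CCC[C@H]12 | intermediate
16 | (1S,2R,4aR,8aR)-1-ethenyl-1,2,4a,5-tetramethyl-1,2,3,4,4a,7,8,8a-octahydronaphthalene | C=C[C@@]1(C)[C@H](C)CC[C@@]2(C)C(C)=CCC[C@H]12 | intermediate
17 | but-2-yne-1,4-diol | OCC#CCO | starting material
18 | 4-{[tert-butyl(dimethyl)silyl]oxy}but-2-yn-1-ol | CC(C)(C)[Si](C)(C)OCC#CCO | intermediate
19 | sodium cyclic alkenylalanate (five-membered C=C–C–O–Al ring; Al on the alkene carbon bearing CH2OSi and carrying two 2-methoxyethoxy groups) | CC(C)(C)[Si](C)(C)OCC1=CCO[Al-]1(OCCOC)OCCOC.[Na+] | intermediate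
20 | (Z)-4-{[tert-butyl(dimethyl)silyl]oxy}-3-iodobut-2-en-1-ol | CC(C)(C)[Si](C)(C)OC/C(I)=C/CO | intermediate
21 | 9-{2-[(1S,2R,4aR,8aR)-1,2,4a,5-tetramethyl-1,2,3,4,4a,7,8,8a-octahydronaphthalen-1-yl]ethyl}-9-borabicyclo[3.3.1]nonane | B1(CC[C@@]3(C)[C@H](C)CC[C@@]4(C)C(C)=CCC[C@H]34)C2CCCC1CCC2 | intermediate
22 | (2E)-3-({[tert-butyl(dimethyl)silyl]oxy}methyl)-5-[(1S,2R,4aR,8aR)-1,2,4a,5-tetramethyl-1,2,3,4,4a,7,8,8a-octahydronaphthalen-1-yl]pent-2-en-1-ol | OC/C=C(/CO[Si](C)(C)C(C)(C)C)CC[C@@]1(C)[C@H](C)CC[C@@]2(C)C(C)=CCC[C@H]12 | intermediate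
23 | icosanoyl chloride | CCCCCCCCCCCCCCCCCCCC(=O)Cl | starting material
24 | (2E)-3-({[tert-butyl(dimethyl)silyl]oxy}methyl)-5-[(1S,2R,4aR,8aR)-1,2,4a,5-tetramethyl-1,2,3,4,4a,7,8,8a-octahydronaphthalen-1-yl]pent-2-en-1-yl icosanoate | CCCCCCCCCCCCCCCCCCCC(=O)OC/C=C(/CO[Si](C)(C)C(C)(C)C)CC[C@@]1(C)[C@H](C)CC[C@@]2(C)C(C)=CCC[C@H]12 | intermediate
25 | (2E)-3-(hydroxymethyl)-5-[(1S,2R,4aR,8aR)-1,2,4a,5-tetramethyl-1,2,3,4,4a,7,8,8a-octahydronaphthalen-1-yl]pent-2-en-1-yl icosanoate | CCCCCCCCCCCCCCCCCCCC(=O)OC/C=C(/CO)CC[C@@]1(C)[C@H](C)CC[C@@]2(C)C(C)=CCC[C@H]12 | target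

**Step count**

Total steps: 16. Longest linear sequence: 14 (steps 1–11 and 14–16); steps 12–13 make the side-chain fragment.

**Steps most likely to fail**

Step 9. The hindered Michael addition (a tetrasubstituted enolate attacking a neopentylic β-carbon) may be outrun by bimolecular aldol condensation at the enal, and ring B may close on the wrong face of the C5 enolate, which would lead to the cis-fused series. The fallback sets out from 10 and comes back at 13; it separates the two bond formations and runs the first under TiCl4 activation. Equilibrating silylation of 10 (Me3SiCl, NaI, Et3N, MeCN) should give the tetrasubstituted silyl enol ether (2E,4S,5R)-4-ethenyl-4,5,8-trimethyl-9-[(trimethylsilyl)oxy]deca-2,8-dienal F1. TiCl4 (CH2Cl2, −78 °C) should then close ring B by an intramolecular Mukaiyama–Michael addition, which is irreversible, involves no free enolate, and holds the bulkier C4(OSiMe3) arm pseudo-equatorial; this gives keto aldehyde 11, here isolated. Piperidinium acetate (PhH, 60 °C) should complete the aldol condensation to 13.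

Step 2. The aldol addition may reverse (retro-aldol on warming or during the dehydration), and the small aldehyde may discriminate the two enolate faces only weakly when the quaternary centre is formed. The fallback sets out from 2 and comes back at 4; it uses a vinyl cation equivalent in place of aldol addition and dehydration. Michael addition of the lithium enolate of 2 to phenyl vinyl sulfoxide (THF, −78 °C) should give, anti to the ring methyl, (3S,4S)-3,4-dimethyl-3-[2-(phenylsulfinyl)ethyl]dihydrofuran-2(3H)-one F2. Thermal syn-elimination of benzenesulfenic acid (PhMe, 110 °C, CaCO3) should then give 4 directly, bypassing 3.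

Step 5. Olefination of the hindered lactol may be slow (its open form is an α-quaternary aldehyde), with competing decomposition of the β-oxygenated ylide. The fallback sets out from 5 and comes back at 10; it uses a stabilised ylide and reveals the enal by redox adjustment before the radical step. Ph3P=CHCO2Me (PhCO2H cat., PhMe, 80 °C) should give methyl (2E,4R,5S)-4-ethenyl-6-hydroxy-4,5-dimethylhex-2-enoate F3. I2, PPh3 and imidazole should convert it into methyl (2E,4R,5S)-4-ethenyl-6-iodo-4,5-dimethylhex-2-enoate F4. i-Bu2AlH (CH2Cl2, −78 °C) should give (2E,4R,5S)-4-ethenyl-6-iodo-4,5-dimethylhex-2-en-1-ol F5, and MnO2 should give (2E,4R,5S)-4-ethenyl-6-iodo-4,5-dimethylhex-2-enal F6. Giese addition of F6 to 8 (Bu3SnH, AIBN, PhH, 80 °C) should then give 10.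

**Further compounds**

F1 | step 9 | (2E,4S,5R)-4-ethenyl-4,5,8-trimethyl-9-[(trimethylsilyl)oxy]deca-2,8-dienal | CC(O[Si](C)(C)C)=C(C)CC[C@@H](C)[C@](C)(C=C)/C=C/C=O
F2 | step 2 | (3S,4S)-3,4-dimethyl-3-[2-(phenylsulfinyl)ethyl]dihydrofuran-2(3H)-one (sulfoxide epimers) | C[C@@H]1COC(=O)[C@@]1(C)CCS(=O)c1ccccc1
F3 | step 5 | methyl (2E,4R,5S)-4-ethenyl-6-hydroxy-4,5-dimethylhex-2-enoate | OC[C@@H](C)[C@](C)(C=C)/C=C/C(=O)OC
F4 | step 5 | methyl (2E,4R,5S)-4-ethenyl-6-iodo-4,5-dimethylhex-2-enoate | IC[C@@H](C)[C@](C)(C=C)/C=C/C(=O)OC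
F5 | step 5 | (2E,4R,5S)-4-ethenyl-6-iodo-4,5-dimethylhex-2-en-1-ol | IC[C@@H](C)[C@](C)(C=C)/C=C/CO
F6 | step 5 | (2E,4R,5S)-4-ethenyl-6-iodo-4,5-dimethylhex-2-enal | IC[C@@H](C)[C@](C)(C=C)/C=C/C=O
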